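**Retrosynthetic overview**
- The strategy rests on the pyran-4-one ring (ring C) of this isoflavone. C4 is an aldehyde-level carbon on C4a, ortho to the phenolic O1 on C8a, which is a salicylaldehyde in disguise. C2=C3 is an alkyne-level two-carbon unit with the B ring on C3 and only H on C2.
- Key disconnection: O1–C2 and C3–C4 are cut together, giving salicylaldehyde 2 (A ring) and aryl silyl alkyne 9 (B ring on the future C3, Me3Si as a removable stand-in for H on the future C2), joined by Rh(III) aldehyde C–H annulation.
- Aldehyde 2 comes from 3,4,5-trimethoxyphenol by ortho-formylation. Alkyne 9 comes from 2,3-dihydroxybenzaldehyde by 3-O-benzylation, 2-O-methylation, one-carbon alkynylation and C-silylation.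
- Ring order: the A and B rings are bought as arenes; the pyranone C ring is the only ring formed (step 6). Protodesilylation at C2 and hydrogenolysis of the benzyl ether finish the route.

Key step: step 6

Remark: the target is an achiral isoflavone with no stereogenic element, so "single enantiomer" is taken to mean the structure as drawn and no stereocontrol is needed.

**Route**

Step 1
Reactants: 1 3,4,5-trimethoxyphenol
Product: 2 6-hydroxy-2,3,4-trimethoxybenzaldehyde
Conditions: MgCl2, Et3N, (CH2O)n, MeCN, reflux; then 1 M HCl
Reagents that add atoms: paraformaldehyde (as formaldehyde), C=O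
Why: Casnati–Skattebøl magnesium-mediated ortho-formylation, in which the magnesium phenoxide delivers formaldehyde to the carbon next to oxygen (the two free ortho positions of 1 are equivalent) and a second formaldehyde oxidises the benzylic alkoxide to the aldehyde by hydride transfer.

Step 2
Reactants: 3 2,3-dihydroxybenzaldehyde
Product: 5 3-(benzyloxy)-2-hydroxybenzaldehyde, via disodium 3-formylbenzene-1,2-diolate 4 (not isolated)
Conditions: NaH (2.2 equiv), DMSO, rt; BnBr (1.0 equiv), rt; aq. HCl
Reagents that add atoms: benzyl bromide, BrCc1ccccc1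
Why: Williamson etherification of the dianion, in which the 2-phenoxide is conjugated with and chelated to the formyl group and is the weaker nucleophile, so one equivalent of benzyl bromide should alkylate the 3-oxygen selectively.

Step 3
Reactants: 5 3-(benzyloxy)-2-hydroxybenzaldehyde
Product: 6 3-(benzyloxy)-2-methoxybenzaldehyde
Conditions: MeI, K2CO3, DMF, rt
Reagents that add atoms: iodomethane, CI
Why: Williamson O-methylation of the remaining phenol under standard carbonate conditions, to which the aldehyde and the benzyl ether are inert.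

Step 4
Reactants: 6 3-(benzyloxy)-2-methoxybenzaldehyde
Product: 7 1-(benzyloxy)-3-ethynyl-2-methoxybenzene
Conditions: MeC(O)C(N2)P(O)(OMe)2, K2CO3, MeOH, 0 °C to rt
Reagents that add atoms: dimethyl (1-diazo-2-oxopropyl)phosphonate, CC(=O)C(=[N+]=[N-])P(=O)(OC)OC
Why: Seyferth–Gilbert homologation in the Ohira–Bestmann variant, in which methanolysis of the reagent gives the diazomethylphosphonate anion that olefinates the non-enolisable aryl aldehyde, and loss of N2 with 1,2-hydrogen shift gives the terminal alkyne under conditions mild enough for both ethers.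

Step 5
Reactants: 7 1-(benzyloxy)-3-ethynyl-2-methoxybenzene
Product: 9 {[3-(benzyloxy)-2-methoxyphenyl]ethynyl}trimethylsilane, via lithium [3-(benzyloxy)-2-methoxyphenyl]acetylide 8 (not isolated)
Conditions: n-BuLi (1.05 equiv), THF, −78 °C; Me3SiCl, −78 °C to rt
Reagents that add atoms: chlorotrimethylsilane, C[Si](C)(C)Cl
Why: Deprotonation of the terminal alkyne by n-BuLi and C-silylation of the acetylide with Me3SiCl, a standard alkyne silylation in which neither aryl ether is metalated at −78 °C.

Step 6
Reactants: 2 6-hydroxy-2,3,4-trimethoxybenzaldehyde; 9 {[3-(benzyloxy)-2-methoxyphenyl]ethynyl}trimethylsilane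
Product: 10 3-[3-(benzyloxy)-2-methoxyphenyl]-5,6,7-trimethoxy-2-(trimethylsilyl)-4H-chromen-4-one
Conditions: [Cp*RhCl2]2 (2.5 mol %), anhydrous Cu(OAc)2 (2.2 equiv), o-xylene, 120 °C, N2
Reagents that add atoms: none
Why: Acetate-assisted O–H and aldehyde C–H metalation of 2 by Cp*Rh(III) should give a five-membered acyl-rhodium phenoxide chelate; alkyne 9 inserts into the Rh–acyl bond (forming C3–C4) to a seven-membered oxa-rhodacycle, C–O reductive elimination (forming O1–C2) releases 10 and Rh(I), and Cu(OAc)2 reoxidises rhodium. The closest known reaction type is the rhodium-catalysed oxidative coupling of salicylaldehydes with internal alkynes to 2,3-disubstituted chromones. The pyran-4-one ring closes as a formal [4+2] oxidative annulation of the O1–C8a–C4a–C4 unit with C2≡C3, the ring-closing event being reductive elimination at O1–C2 after migratory insertion has made C3–C4; no stereocentre is formed. The step needs the aryl-bearing alkyne carbon to bond to the acyl carbon (aryl at C3, silicon at C2) and needs insertion to outrun loss of CO from the acyl rhodium. The bulky Me3Si group should stay on the carbon bound to rhodium (longer Rh–C bond, stabilisation of a metal–carbon bond alpha to silicon), an orientation that rests on analogy with Larock-type annulations of silyl alkynes, and the phenoxide chelate holds the acyl rhodium against decarbonylation.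

Step 7
Reactants: 10 3-[3-(benzyloxy)-2-methoxyphenyl]-5,6,7-trimethoxy-2-(trimethylsilyl)-4H-chromen-4-one
Product: 11 3-[3-(benzyloxy)-2-methoxyphenyl]-5,6,7-trimethoxy-4H-chromen-4-one
Conditions: TBAF (1.5 equiv), AcOH (1.5 equiv), THF, 0 °C to rt
Reagents that add atoms: none
Why: Fluoride-induced protodesilylation, in which fluoride attacks silicon and the C2 carbanion (an sp2 anion stabilised by the ring oxygen) is protonated by acetic acid, which also keeps the medium from becoming basic enough to open the pyranone ring.

Step 8
Reactants: 11 3-[3-(benzyloxy)-2-methoxyphenyl]-5,6,7-trimethoxy-4H-chromen-4-one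
Product: 12 3-(3-hydroxy-2-methoxyphenyl)-5,6,7-trimethoxy-4H-chromen-4-one (target)
Conditions: H2 (1 atm), 10% Pd/C, EtOAc–MeOH, rt, stopped at full conversion of 11
Reagents that add atoms: none
Why: Catalytic hydrogenolysis of the aryl benzyl ether on Pd/C, which should be faster than hydrogenation of the conjugated trisubstituted C2=C3 bond of the isoflavone when the reaction is stopped at full conversion.

**Compound list**

1 | 3,4,5-trimethoxyphenol | COc1cc(O)cc(OC)c1OC | starting material
2 | 6-hydroxy-2,3,4-trimethoxybenzaldehyde | COc1cc(O)c(C=O)c(OC)c1OC | intermediate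
3 | 2,3-dihydroxybenzaldehyde | O=Cc1cccc(O)c1O | starting material
4 | disodium 3-formylbenzene-1,2-diolate | O=Cc1cccc([O-])c1[O-].[Na+].[Na+] | intermediate (not isolated)
5 | 3-(benzyloxy)-2-hydroxybenzaldehyde | O=Cc1cccc(OCc2ccccc2)c1O | intermediate
6 | 3-(benzyloxy)-2-methoxybenzaldehyde | COc1c(C=O)cccc1OCc1ccccc1 | intermediate
7 | 1-(benzyloxy)-3-ethynyl-2-methoxybenzene | COc1c(C#C)cccc1OCc1ccccc1 | intermediate
8 | lithium [3-(benzyloxy)-2-methoxyphenyl]acetylide | [Li]C#Cc1cccc(OCc2ccccc2)c1OC | intermediate (not isolated)
9 | {[3-(benzyloxy)-2-methoxyphenyl]ethynyl}trimethylsilane | COc1c(OCc2ccccc2)cccc1C#C[Si](C)(C)C | intermediate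
10 | 3-[3-(benzyloxy)-2-methoxyphenyl]-5,6,7-trimethoxy-2-(trimethylsilyl)-4H-chromen-4-one | COc1cc2oc([Si](C)(C)C)c(-c3cccc(OCc4ccccc4)c3OC)c(=O)c2c(OC)c1OC | intermediate
11 | 3-[3-(benzyloxy)-2-methoxyphenyl]-5,6,7-trimethoxy-4H-chromen-4-one | COc1cc2occ(-c3cccc(OCc4ccccc4)c3OC)c(=O)c2c(OC)c1OC | intermediate
12 | 3-(3-hydroxy-2-methoxyphenyl)-5,6,7-trimethoxy-4H-chromen-4-one | COc1cc2occ(-c3cccc(O)c3OC)c(=O)c2c(OC)c1OC | target

**Step count**

Total steps: 8. Longest linear sequence: 7 steps (from 3 through steps 2, 3, 4, 5, 6, 7 and 8); the A-ring branch contributes step 1.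

**Steps most likely to fail**

Step 6 (key annulation). The alkyne may insert with the opposite orientation, which would put silicon at C3 and the aryl group at C2. The silyl alkyne may also be desilylated or oxidatively homocoupled by copper at 120 °C before it is consumed, or the acyl rhodium may lose CO. The fallback is the chalcone route, which sets out from 1 and 6 and comes back at 11.
- Phenol 1 would be C-acetylated (AcOH, BF3·OEt2, 80 °C, Friedel–Crafts/Fries) to 1-(6-hydroxy-2,3,4-trimethoxyphenyl)ethan-1-one F1.
- Claisen–Schmidt condensation of F1 with aldehyde 6 (KOH, EtOH, rt) would give (E)-3-[3-(benzyloxy)-2-methoxyphenyl]-1-(6-hydroxy-2,3,4-trimethoxyphenyl)prop-2-en-1-one F2.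
- Oxidative 1,2-aryl migration (Tl(NO3)3·3H2O, MeOH/HC(OMe)3) would move the B ring to the alpha carbon and give racemic 2-[3-(benzyloxy)-2-methoxyphenyl]-1-(6-hydroxy-2,3,4-trimethoxyphenyl)-3,3-dimethoxypropan-1-one F3.
- HCl in MeOH at reflux would close the pyranone ring with loss of methanol to give 11, after which step 8 follows.

Step 7 (protodesilylation). Fluoride or adventitious hydroxide may add at C2 and open the pyranone ring, or C–Si cleavage may stall in the buffered medium. The fallback turns ring opening into the plan; it sets out from 10 and comes back at 11.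
- KOH in aqueous EtOH at reflux would cleave 10 (desilylation and retro-Claisen loss of C2) to the deoxybenzoin 2-[3-(benzyloxy)-2-methoxyphenyl]-1-(6-hydroxy-2,3,4-trimethoxyphenyl)ethan-1-one F4.
- N,N-Dimethylformamide dimethyl acetal (toluene, 100 °C) would put C2 back and close the ring to 11, the classical deoxybenzoin isoflavone synthesis.

Step 8 (hydrogenolysis). The C2=C3 bond may be over-reduced to the isoflavanone, or debenzylation may stay incomplete if the reaction is stopped early. The fallback inverts the last two operations so that the silyl group shields the double bond; it sets out from 10 and comes back at 12.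
- Hydrogenolysis of 10 (H2, Pd/C, EtOAc–MeOH), whose C2=C3 bond is tetrasubstituted and hindered, would give 3-(3-hydroxy-2-methoxyphenyl)-5,6,7-trimethoxy-2-(trimethylsilyl)-4H-chromen-4-one F5.
- TBAF/AcOH in THF would then remove the silyl group to give 12.

Further compounds
F1 | step 6 | 1-(6-hydroxy-2,3,4-trimethoxyphenyl)ethan-1-one | CC(=O)c1c(O)cc(OC)c(OC)c1OC
F2 | step 6 | (E)-3-[3-(benzyloxy)-2-methoxyphenyl]-1-(6-hydroxy-2,3,4-trimethoxyphenyl)prop-2-en-1-one | COc1cc(O)c(C(=O)/C=C/c2cccc(OCc3ccccc3)c2OC)c(OC)c1OC
F3 | step 6 | rac-2-[3-(benzyloxy)-2-methoxyphenyl]-1-(6-hydroxy-2,3,4-trimethoxyphenyl)-3,3-dimethoxypropan-1-one | COc1cc(O)c(C(=O)C(C(OC)OC)c2cccc(OCc3ccccc3)c2OC)c(OC)c1OC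
F4 | step 7 | 2-[3-(benzyloxy)-2-methoxyphenyl]-1-(6-hydroxy-2,3,4-trimethoxyphenyl)ethan-1-one | COc1cc(O)c(C(=O)Cc2cccc(OCc3ccccc3)c2OC)c(OC)c1OC
F5 | step 8 | 3-(3-hydroxy-2-methoxyphenyl)-5,6,7-trimethoxy-2-(trimethylsilyl)-4H-chromen-4-one | COc1cc2oc([Si](C)(C)C)c(-c3cccc(O)c3OC)c(=O)c2c(OC)c1OC
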